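**Retrosynthetic overview**
1. Target ⇒ (13R)-allylic alcohol (acetylation last). The 14-membered carbocycle and the C-12–C-13 bond come from a ring-contracting 1,2-boronate shift: a 15-membered cyclic diazonium boronate (C-13 diazoalkane added to the C-12 alkenylboronate) loses N2, then C–B is oxidised to C–OH.
2. The seco compound is a cis-α-methylene-γ-butyrolactone carrying CH2CHO (C-14/C-13) on C-1 and the trienylboronic acid on C-2. The lactone (C-1–C-2 bond, both stereocentres) comes from an enantioselective allylboration/lactonisation of a C-2 enal with a 2-(methoxycarbonyl)allylboronate.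
3. Allylboronate ⇐ dioxolanylmethyl Grignard reagent + methyl propiolate + ICH2Bpin (carbocupration/alkylation).
4. Enal–alkenylboronate ⇐ boron–Wittig olefination of a twelve-carbon dialdehyde ⇐ B-alkyl Suzuki union (C-6–C-7) of a dienol and an (E)-iodoalkenol made by Zr-catalysed carboalumination.
5. Ring order: γ-lactone first (step 7), then the 15-membered boracycle, which contracts to the 14-membered carbocycle (step 9).

Assumption: atom labels C-1 to C-20 follow cembrane numbering of the target (C-1 = ring-fusion CH bearing the lactone α-carbon C-15, C-2 = lactone O–CH, C-13 = acetoxy carbon, C-17 = exocyclic CH2); the four starting materials and all named reagents are taken as commercial; Bpin = 4,4,5,5-tetramethyl-1,3,2-dioxaborolan-2-yl.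

**Step 1**
Reactants: 1 pent-4-yn-1-ol
Product: 3 (4E)-5-iodo-4-methylpent-4-en-1-ol, via alkenylalane 2 (not isolated)
Conditions: AlMe3 (3 equiv), Cp2ZrCl2 (25 mol %), CH2Cl2, 0 → 23 °C; then I2, THF, −30 → 0 °C; aq. K2CO3 work-up
Reagents that add atoms: trimethylaluminium, C[Al](C)C; iodine, II
Why: Zirconium-catalysed carboalumination (Negishi) adds Me and Al syn across the terminal alkyne with Me on the internal carbon, and iodinolysis of the C–Al bond goes with retention, which fixes the E trisubstituted alkene (future C-7=C-8).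

**Step 2**
Reactants: 4 (2E)-3-methylpent-2-en-4-yn-1-ol
Product: 5 (2E)-3-methylpenta-2,4-dien-1-ol
Conditions: H2 (1 atm), Pd/CaCO3 poisoned with Pb(OAc)2 (Lindlar), quinoline, pentane–Et2O, 0 °C, stopped after 1 equiv H2
Reagents that add atoms: none
Why: Lindlar semihydrogenation reduces the terminal alkyne to the vinyl group and leaves the existing E alkene (future C-3=C-4) untouched.

**Step 3**
Reactants: 5 (2E)-3-methylpenta-2,4-dien-1-ol; 3 (4E)-5-iodo-4-methylpent-4-en-1-ol
Product: 7 (2E,6E)-3,7-dimethyldeca-2,6-diene-1,10-diol, via homoallylic B-alkyl-9-BBN borane 6 (not isolated)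
Conditions: 9-BBN (2.2 equiv), THF, 0 → 23 °C; then 3, PdCl2(dppf) (5 mol %), AsPh3, Cs2CO3, DMF–H2O, 23 °C
Reagents that add atoms: none
Why: 9-BBN hydroborates only the monosubstituted terminus of the diene (anti-Markovnikov, after the OH has been capped as its borinate), and the B-alkyl Suzuki–Miyaura coupling with the alkenyl iodide proceeds with retention, forming C-6–C-7 with both E alkenes intact.

**Step 4**
Reactants: 7 (2E,6E)-3,7-dimethyldeca-2,6-diene-1,10-diol
Product: 8 (2E,6E)-3,7-dimethyldeca-2,6-dienedial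
Conditions: TEMPO (10 mol %), PhI(OAc)2 (2.3 equiv), CH2Cl2, 23 °C
Reagents that add atoms: none
Why: TEMPO/PhI(OAc)2 oxidation takes both primary alcohols to aldehydes without over-oxidation and without E/Z isomerisation of the new enal.

**Step 5**
Reactants: 8 (2E,6E)-3,7-dimethyldeca-2,6-dienedial
Product: 9 (2E,6E,10Z)-3,7-dimethyl-11-(4,4,5,5-tetramethyl-1,3,2-dioxaborolan-2-yl)dodeca-2,6,10-trienal
Conditions: CH3CH(Bpin)2 (1.05 equiv), lithium 2,2,6,6-tetramethylpiperidide (1.05 equiv), THF, 0 °C; then 8, −78 → 0 °C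
Reagents that add atoms: 1,1-bis(4,4,5,5-tetramethyl-1,3,2-dioxaborolan-2-yl)ethane, CC(B1OC(C)(C)C(C)(C)O1)B1OC(C)(C)C(C)(C)O1
Why: Boron–Wittig olefination, in which the lithiated gem-diboronate adds to the saturated aldehyde faster than to the β,β-disubstituted enal and syn B–O elimination places the chain trans to the remaining Bpin (cis to methyl), the geometry needed for the later E C-11=C-12 alkene.

**Step 6**
Reactants: 10 (1,3-dioxolan-2-ylmethyl)magnesium bromide; 11 methyl prop-2-ynoate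
Product: 14 methyl (2E)-4-(1,3-dioxolan-2-yl)-2-[(4,4,5,5-tetramethyl-1,3,2-dioxaborolan-2-yl)methyl]but-2-enoate, via alkylcopper 12 (not isolated), via α-cuprio acrylate 13 (not isolated)
Conditions: CuBr·SMe2 (1.0 equiv), THF, −78 °C; 11, −78 °C; then HMPA, ICH2Bpin, −78 → 0 °C
Reagents that add atoms: 2-(iodomethyl)-4,4,5,5-tetramethyl-1,3,2-dioxaborolane, ICB1OC(C)(C)C(C)(C)O1
Why: Syn carbocupration of the propiolate followed by alkylation of the α-cuprio acrylate with ICH2Bpin (Hall-type synthesis of 2-alkoxycarbonyl allylboronates) puts the C-14 methylene cis to CH2B, which is also the thermodynamically preferred geometry.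

**Step 7**
Reactants: 9 (2E,6E,10Z)-3,7-dimethyl-11-(4,4,5,5-tetramethyl-1,3,2-dioxaborolan-2-yl)dodeca-2,6,10-trienal; 14 methyl (2E)-4-(1,3-dioxolan-2-yl)-2-[(4,4,5,5-tetramethyl-1,3,2-dioxaborolan-2-yl)methyl]but-2-enoate
Product: 16 (4S,5S)-4-(1,3-dioxolan-2-ylmethyl)-5-[(1E,5E,9Z)-2,6-dimethyl-10-(4,4,5,5-tetramethyl-1,3,2-dioxaborolan-2-yl)undeca-1,5,9-trien-1-yl]-3-methylideneoxolan-2-one, via O-boryl hydroxy ester 15 (not isolated)
Conditions: (R)-3,3'-bis(2,4,6-triisopropylphenyl)-1,1'-binaphthyl-2,2'-diyl hydrogen phosphate (10 mol %), 4 Å MS, toluene, −20 → 23 °C; then TsOH·H2O (10 mol %), 23 °C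
Reagents that add atoms: none
Why: Chiral-phosphoric-acid-catalysed allylboration of the aldehyde through a closed chair transition state, in which the γ-substituent cis to CH2B sits axial and gives the syn adduct (hence the cis lactone), the (R)-acid directs attack to the Re face of the enal (2S, therefore 1S), and the alkoxide lactonises onto the methyl ester while the alkenyl-Bpin stays inert.

**Step 8**
Reactants: 16 (4S,5S)-4-(1,3-dioxolan-2-ylmethyl)-5-[(1E,5E,9Z)-2,6-dimethyl-10-(4,4,5,5-tetramethyl-1,3,2-dioxaborolan-2-yl)undeca-1,5,9-trien-1-yl]-3-methylideneoxolan-2-one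
Product: 17 [(2Z,6E,10E)-6,10-dimethyl-11-[(2S,3S)-4-methylidene-5-oxo-3-(2-oxoethyl)oxolan-2-yl]undeca-2,6,10-trien-2-yl]boronic acid
Conditions: NaIO4 (4 equiv), 1 M aq. HCl, THF, 23 °C
Reagents that add atoms: water, O
Why: Acid hydrolysis of the dioxolane and of the pinacol boronate is driven to completion because periodate cleaves both liberated 1,2-diols, while lactone, alkenes and the C–B bond are inert.

**Step 9**
Reactants: 17 [(2Z,6E,10E)-6,10-dimethyl-11-[(2S,3S)-4-methylidene-5-oxo-3-(2-oxoethyl)oxolan-2-yl]undeca-2,6,10-trien-2-yl]boronic acid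
Product: 23 (3aS,5R,6E,10E,14E,15aS)-5-hydroxy-6,10,14-trimethyl-3-methylidene-3a,4,5,8,9,12,13,15a-octahydrocyclotetradeca[b]furan-2(3H)-one, via N-triftosylhydrazone 18 (not isolated), via tartrate boronate hydrazone 19 (not isolated), via C-13 diazoalkane 20 (not isolated), via 15-membered cyclic diazonium boronate 21 (not isolated), via macrocyclic allylboronate 22 (not isolated)
Conditions: 2-(trifluoromethyl)benzenesulfonyl hydrazide (1.0 equiv), THF, 0 → 23 °C; diisopropyl tartrate (1.05 equiv, with the enantiomer chosen for the 13R alcohol), 4 Å MS; NaH (1.05 equiv), −20 °C; syringe pump into THF (final 0.5 mM), 30 °C; then 30 % aq. H2O2, aq. NaHCO3, 0 °C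
Reagents that add atoms: hydrogen peroxide, OO
Why: Proposed new method: base-triggered slow release of a non-stabilised diazoalkane at C-13 at high dilution lets the nucleophilic diazo carbon add to the Lewis-acidic tartrate alkenylboronate at the other chain end to give a 15-membered cyclic diazonium boronate, loss of N2 then drives a stereospecific 1,2-shift of the alkenyl carbon C-12 from boron to C-13 (anti to N2, alkene geometry retained) that contracts the boracycle to the 14-membered carbocycle with boron exocyclic on C-13, the C2-symmetric tartrate on boron is intended to select the diazo face so that retentive oxidation gives the 13R alcohol; the closest known reaction types are the intermolecular homologation of alkenylboronic acids with diazoalkanes generated from sulfonylhydrazones (Barluenga–Valdés type coupling, here with oxidative work-up) and chiral-diol-directed 1,2-boronate shifts (Matteson type), and what is not known is the macrocyclising, ring-contracting mode and diol control at the diazo carbon.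

**Step 10**
Reactants: 23 (3aS,5R,6E,10E,14E,15aS)-5-hydroxy-6,10,14-trimethyl-3-methylidene-3a,4,5,8,9,12,13,15a-octahydrocyclotetradeca[b]furan-2(3H)-one
Product: 24 (3aS,5R,6E,10E,14E,15aS)-6,10,14-trimethyl-3-methylidene-2-oxo-2,3,3a,4,5,8,9,12,13,15a-decahydrocyclotetradeca[b]furan-5-yl acetate
Conditions: Ac2O, DMAP (cat.), pyridine, CH2Cl2, 0 → 23 °C
Reagents that add atoms: acetic anhydride, CC(=O)OC(C)=O
Why: DMAP-catalysed acylation of the secondary allylic alcohol occurs at oxygen with retention at C-13 and gives the target.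

**Compound list**
1 | pent-4-yn-1-ol | C#CCCCO | starting material
2 | dimethyl{(1E)-5-[(dimethylalumanyl)oxy]-2-methylpent-1-en-1-yl}alumane (alkenylalane) | C[Al](C)OCCC/C(C)=C/[Al](C)C | intermediate
3 | (4E)-5-iodo-4-methylpent-4-en-1-ol | OCCC/C(C)=C/I | intermediate
4 | (2E)-3-methylpent-2-en-4-yn-1-ol | OC/C=C(\C)C#C | starting material
5 | (2E)-3-methylpenta-2,4-dien-1-ol | OC/C=C(\C)C=C | intermediate
6 | 9-[(3E)-5-(9-borabicyclo[3.3.1]nonan-9-yloxy)-3-methylpent-3-en-1-yl]-9-borabicyclo[3.3.1]nonane | C(/C=C(\C)CCB1C2CCCC1CCC2)OB1C2CCCC1CCC2 | intermediate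
7 | (2E,6E)-3,7-dimethyldeca-2,6-diene-1,10-diol | OC/C=C(\C)CC/C=C(\C)CCCO | intermediate
8 | (2E,6E)-3,7-dimethyldeca-2,6-dienedial | O=C/C=C(\C)CC/C=C(\C)CCC=O | intermediate
9 | (2E,6E,10Z)-3,7-dimethyl-11-(4,4,5,5-tetramethyl-1,3,2-dioxaborolan-2-yl)dodeca-2,6,10-trienal | O=C/C=C(\C)CC/C=C(\C)CC/C=C(\C)B1OC(C)(C)C(C)(C)O1 | intermediate
10 | (1,3-dioxolan-2-ylmethyl)magnesium bromide | Br[Mg]CC1OCCO1 | starting material
11 | methyl prop-2-ynoate | C#CC(=O)OC | starting material
12 | (1,3-dioxolan-2-ylmethyl)copper (MgBr2 complex) | [Cu]CC1OCCO1 | intermediate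
13 | methyl (2Z)-2-cuprio-4-(1,3-dioxolan-2-yl)but-2-enoate | COC(=O)/C([Cu])=C/CC1OCCO1 | intermediate
14 | methyl (2E)-4-(1,3-dioxolan-2-yl)-2-[(4,4,5,5-tetramethyl-1,3,2-dioxaborolan-2-yl)methyl]but-2-enoate | COC(=O)/C(CB1OC(C)(C)C(C)(C)O1)=C/CC2OCCO2 | intermediate
15 | methyl (3S,4S,5E,9E,13Z)-3-(1,3-dioxolan-2-ylmethyl)-6,10-dimethyl-2-methylidene-14-(Bpin)-4-[(Bpin)oxy]pentadeca-5,9,13-trienoate | COC(=O)C(=C)[C@H](CC1OCCO1)[C@@H](OB2OC(C)(C)C(C)(C)O2)/C=C(\C)CC/C=C(\C)CC/C=C(\C)B3OC(C)(C)C(C)(C)O3 | intermediate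
16 | (4S,5S)-4-(1,3-dioxolan-2-ylmethyl)-5-[(1E,5E,9Z)-2,6-dimethyl-10-(4,4,5,5-tetramethyl-1,3,2-dioxaborolan-2-yl)undeca-1,5,9-trien-1-yl]-3-methylideneoxolan-2-one | C=C1C(=O)O[C@@H](/C=C(\C)CC/C=C(\C)CC/C=C(\C)B2OC(C)(C)C(C)(C)O2)[C@H]1CC3OCCO3 | intermediate
17 | [(2Z,6E,10E)-6,10-dimethyl-11-[(2S,3S)-4-methylidene-5-oxo-3-(2-oxoethyl)oxolan-2-yl]undeca-2,6,10-trien-2-yl]boronic acid | C=C1C(=O)O[C@@H](/C=C(\C)CC/C=C(\C)CC/C=C(\C)B(O)O)[C@H]1CC=O | intermediate
18 | (E)-N-[2-(trifluoromethyl)benzenesulfonyl]hydrazone of aldehyde 17 (free boronic acid) | C=C1C(=O)O[C@@H](/C=C(\C)CC/C=C(\C)CC/C=C(\C)B(O)O)[C@H]1C/C=N/NS(=O)(=O)c2ccccc2C(F)(F)F | intermediate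
19 | diisopropyl trans-1,3,2-dioxaborolane-4,5-dicarboxylate (tartrate) ester of 18 (the SMILES of 19–22 omit the configuration of the tartrate) | C=C1C(=O)O[C@@H](/C=C(\C)CC/C=C(\C)CC/C=C(\C)B2OC(C(=O)OC(C)C)C(C(=O)OC(C)C)O2)[C@H]1C/C=N/NS(=O)(=O)c3ccccc3C(F)(F)F | intermediate
20 | C-13 diazoalkane (2-diazoethyl on C-1 of the lactone; tartrate alkenylboronate at C-12) | C=C1C(=O)O[C@@H](/C=C(\C)CC/C=C(\C)CC/C=C(\C)B2OC(C(=O)OC(C)C)C(C(=O)OC(C)C)O2)[C@H]1CC=[N+]=[N-] | intermediate
21 | 15-membered cyclic diazonium boronate (zwitterion; tetracoordinate B bonded to C-12 and C-13, N2+ on C-13, tartrate on B) | C=C1C(=O)O[C@H]2/C=C(\C)CC/C=C(\C)CC/C=C(\C)[B-]3(OC(C(=O)OC(C)C)C(C(=O)OC(C)C)O3)[C@H]([N+]#N)C[C@@H]12 | intermediate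
22 | 14-membered (13R)-allylboronic ester (diisopropyl tartrate boronate on C-13) | C=C1C(=O)O[C@H]2/C=C(\C)CC/C=C(\C)CC/C=C(\C)[C@H](B3OC(C(=O)OC(C)C)C(C(=O)OC(C)C)O3)C[C@@H]12 | intermediate
23 | (3aS,5R,6E,10E,14E,15aS)-5-hydroxy-6,10,14-trimethyl-3-methylidene-3a,4,5,8,9,12,13,15a-octahydrocyclotetradeca[b]furan-2(3H)-one | C=C1C(=O)O[C@H]2/C=C(\C)CC/C=C(\C)CC/C=C(\C)[C@H](O)C[C@@H]12 | intermediate
24 | (3aS,5R,6E,10E,14E,15aS)-6,10,14-trimethyl-3-methylidene-2-oxo-2,3,3a,4,5,8,9,12,13,15a-decahydrocyclotetradeca[b]furan-5-yl acetate (CNP0182196.1) | C=C1C(=O)O[C@H]2/C=C(\C)CC/C=C(\C)CC/C=C(\C)[C@H](OC(C)=O)C[C@@H]12 | target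

**Step count and risks**
Total steps: 10. Longest linear sequence: 8 (steps 1, 3, 4, 5, 7, 8, 9, 10).

Most likely to fail:

Step 9 (the proposed new ring-contracting diazo–boronate shift). The risks are three:
- oligomerisation instead of cyclisation;
- dipolar cycloaddition of the diazoalkane to the α-methylene lactone;
- weak induction by the tartrate.

Fallback with known chemistry, setting out from 17 and returning at 23: iododeboronation of 17 with N-iodosuccinimide in MeCN (retention) gives 2-[(2S,3S)-2-[(1E,5E,9E)-10-iodo-2,6-dimethylundeca-1,5,9-trien-1-yl]-4-methylidene-5-oxooxolan-3-yl]acetaldehyde F1. Nozaki–Hiyama–Kishi macrocyclisation (CrCl2, catalytic NiCl2, DMSO–THF, 1 mM) closes the same C-12–C-13 bond and gives 23 together with its C-13 epimer, the (3aS,5S,15aS)-alcohol F2. The mixture is converged by MnO2 oxidation to the macrocyclic enone (3aS,6E,10E,14E,15aS)-6,10,14-trimethyl-3-methylidene-3a,4,8,9,12,13-hexahydrocyclotetradeca[b]furan-2,5(3H,15aH)-dione F3 and reduction with (S)-2-methyl-CBS-oxazaborolidine/catecholborane, which delivers 23.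

Step 7 (rate and enantioselectivity of the phosphoric-acid-catalysed allylboration with the deactivated, γ-substituted 2-alkoxycarbonyl allylboronate). Fallback setting out from 9 and 14 and returning at 16: Sc(OTf)3-catalysed allylboration/lactonisation (toluene, 23 °C) gives the racemic cis-lactone, that is 16 together with its enantiomer, the (4R,5R)-lactone F4. Preparative chiral SFC then supplies 16, so resolution replaces asymmetric catalysis.

Step 5 (discrimination between the two aldehydes, and geometry of the boron–Wittig product). Fallback setting out from 3 and 5 and returning at 9, which separates the two carbonyls by oxidation state: TEMPO/PhI(OAc)2 oxidation of 3 gives (4E)-5-iodo-4-methylpent-4-enal F5. Hydroboration of 5 with 9-BBN (until no B–H remains) and Suzuki coupling with F5 gives (4E,8E)-10-hydroxy-4,8-dimethyldeca-4,8-dienal F6. Boron–Wittig olefination of F6 (2.1 equiv of lithiated reagent, the first consumed by the OH) gives (2E,6E,10Z)-3,7-dimethyl-11-(4,4,5,5-tetramethyl-1,3,2-dioxaborolan-2-yl)dodeca-2,6,10-trien-1-ol F7, and MnO2 oxidation of the allylic alcohol gives 9.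

**Further compounds**
F1 | step 9 | 2-[(2S,3S)-2-[(1E,5E,9E)-10-iodo-2,6-dimethylundeca-1,5,9-trien-1-yl]-4-methylidene-5-oxooxolan-3-yl]acetaldehyde | C=C1C(=O)O[C@@H](/C=C(\C)CC/C=C(\C)CC/C=C(\C)I)[C@H]1CC=O
F2 | step 9 | (3aS,5S,6E,10E,14E,15aS)-5-hydroxy-6,10,14-trimethyl-3-methylidene-3a,4,5,8,9,12,13,15a-octahydrocyclotetradeca[b]furan-2(3H)-one | C=C1C(=O)O[C@H]2/C=C(\C)CC/C=C(\C)CC/C=C(\C)[C@@H](O)C[C@@H]12
F3 | step 9 | (3aS,6E,10E,14E,15aS)-6,10,14-trimethyl-3-methylidene-3a,4,8,9,12,13-hexahydrocyclotetradeca[b]furan-2,5(3H,15aH)-dione | C=C1C(=O)O[C@H]2/C=C(\C)CC/C=C(\C)CC/C=C(\C)C(=O)C[C@@H]12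
F4 | step 7 | (4R,5R)-4-(1,3-dioxolan-2-ylmethyl)-5-[(1E,5E,9Z)-2,6-dimethyl-10-(4,4,5,5-tetramethyl-1,3,2-dioxaborolan-2-yl)undeca-1,5,9-trien-1-yl]-3-methylideneoxolan-2-one | C=C1C(=O)O[C@H](/C=C(\C)CC/C=C(\C)CC/C=C(\C)B2OC(C)(C)C(C)(C)O2)[C@@H]1CC3OCCO3
F5 | step 5 | (4E)-5-iodo-4-methylpent-4-enal | O=CCC/C(C)=C/I
F6 | step 5 | (4E,8E)-10-hydroxy-4,8-dimethyldeca-4,8-dienal | O=CCC/C(C)=C/CC/C(C)=C/CO
F7 | step 5 | (2E,6E,10Z)-3,7-dimethyl-11-(4,4,5,5-tetramethyl-1,3,2-dioxaborolan-2-yl)dodeca-2,6,10-trien-1-ol | OC/C=C(\C)CC/C=C(\C)CC/C=C(\C)B1OC(C)(C)C(C)(C)O1
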